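**Strategy.** The trimethylcyclohexane ring is cut into two three-carbon halves: C1–C2–C3 (C1 is the gem-dimethyl carbon) and C4–C5–C6 (C5 with its methyl, C6 with the first chain carbon C7; carotenoid numbering). Ring carbons C1–C6, the three methyls and C7 are exactly two isoprenoid C5 units, 3-methylbut-2-enal and an ester-stabilised allylic phosphonium ylide. One annulation joins them: the ylide γ-carbon (C6) adds to the β,β-dimethyl terminus (C1), and the ylide carbon (C4) then olefinates the aldehyde (C3), giving ethyl safranate. Partial hydrogenation, Sharpless epoxidation of β-cyclogeraniol and anti hydrolysis set the trans-5,6-diol; Horner–Wadsworth–Emmons and Wittig couplings build the polyenal.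

Key step: step 1

Remark: the target is the all-E (5R,6R) trans-diol; phosphonium salt 2 is taken as the commercial reagent, and its double-bond geometry is lost in ylide 3.

**Step 1**
Reactants: 1 3-methylbut-2-enal; 2 [(2E)-4-ethoxy-2-methyl-4-oxobut-2-en-1-yl]triphenylphosphonium bromide
Product: 5 ethyl safranate (ethyl 2,6,6-trimethylcyclohexa-1,3-diene-1-carboxylate), via allylic ylide 3 (not isolated), via ylide aldehyde 4 (not isolated)
Conditions: NaH, THF, 0 °C; then 1, DMF, 0 °C to 60 °C
Reagents that add atoms: none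
Why: NaH converts 2 into the ambident ester-conjugated allylic ylide 3, whose γ-carbon (future C6, α to the ester) adds in conjugate fashion to the β,β-dimethyl terminus of enal 1 and so forms the quaternary C1–C6 bond. Proton transfer from C6 to the aldehyde enolate gives ylide aldehyde 4, in which the ylide carbon C4 and the formyl carbon C3 are placed for ring closure. Intramolecular Wittig olefination (6-exo-trig attack of C4 on the C3 carbonyl, then loss of Ph3P=O) closes the six-membered ring as the C3=C4 double bond and makes the sequence irreversible. The closest known reaction type is the conjugate addition/intramolecular Wittig annulation of allylic phosphorus ylides with α,β-unsaturated carbonyl compounds to cyclohexa-1,3-dienes. No stereocentre is formed: C1 becomes the gem-dimethyl quaternary carbon and C3 to C6 stay trigonal, so C5 and C6 are set later by reagent control. The step needs γ-1,4- instead of α-1,2-attack of the ylide on the enal, which the ester favours by localising charge on the γ-carbon and a polar medium at moderate temperature favours by keeping 1,2-adducts reversible.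

**Step 2**
Reactants: 5 ethyl safranate
Product: 6 ethyl β-cyclogeranate (ethyl 2,6,6-trimethylcyclohex-1-ene-1-carboxylate)
Conditions: H2 (1 atm), RhCl(PPh3)3 (5 mol%), benzene/EtOH, rt
Reagents that add atoms: none
Why: Homogeneous catalytic hydrogenation with RhCl(PPh3)3 should reduce only the unhindered cis-disubstituted C3=C4 bond, because the tetrasubstituted ester-conjugated C5=C6 bond cannot bind the rhodium centre.

**Step 3**
Reactants: 6 ethyl β-cyclogeranate
Product: 7 β-cyclogeraniol ((2,6,6-trimethylcyclohex-1-en-1-yl)methanol)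
Conditions: iBu2AlH (2.5 equiv), CH2Cl2, −78 °C to 0 °C; aq. potassium sodium tartrate
Reagents that add atoms: none
Why: Hydride reduction with iBu2AlH takes the hindered conjugated ester to the allylic alcohol in 1,2-fashion and leaves the tetrasubstituted alkene untouched.

**Step 4**
Reactants: 7 β-cyclogeraniol
Product: 8 [(1S,6S)-2,2,6-trimethyl-7-oxabicyclo[4.1.0]heptan-1-yl]methanol (the (5S,6S)-5,6-epoxide in carotenoid numbering)
Conditions: Ti(OiPr)4, L-(+)-diethyl tartrate, t-BuOOH, 4 Å molecular sieves, CH2Cl2, −20 °C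
Reagents that add atoms: tert-butyl hydroperoxide, CC(C)(C)OO
Why: In the Sharpless asymmetric epoxidation the titanium tartrate complex binds the allylic hydroxyl and, with the L-(+)-tartrate, should deliver oxygen to the face of C5=C6 that gives the (1S,6S)-epoxide, which fixes the configuration of the future C6–O bond by reagent control.

**Step 5**
Reactants: 8 epoxy alcohol
Product: 9 (1S,2R)-1-(hydroxymethyl)-2,6,6-trimethylcyclohexane-1,2-diol (trans-diol)
Conditions: HClO4 (cat.), THF/H2O, 0 °C to rt
Reagents that add atoms: water, O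
Why: In this acid-catalysed epoxide hydrolysis water should open the protonated epoxide at the tertiary carbon remote from the hydroxymethyl group (C5) with inversion, so the C5 hydroxyl ends anti to the retained C6 oxygen and the trans-(5R,6R) relationship of the target results.

**Step 6**
Reactants: 9 triol
Product: 10 (1R,2R)-1,2-dihydroxy-2,6,6-trimethylcyclohexane-1-carbaldehyde
Conditions: SO3·pyridine, DMSO, Et3N, CH2Cl2, 0 °C
Reagents that add atoms: none
Why: The Parikh–Doering oxidation converts only the primary alcohol, since the two tertiary hydroxyls cannot be oxidised and the aldehyde has no α-hydrogen to epimerise.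

**Step 7**
Reactants: 10 hydroxy aldehyde; 11 ethyl (2E)-4-(diethoxyphosphoryl)-3-methylbut-2-enoate
Product: 12 ethyl (2E,4E)-5-[(1R,2R)-1,2-dihydroxy-2,6,6-trimethylcyclohexyl]-3-methylpenta-2,4-dienoate
Conditions: 11, LiN(SiMe3)2, THF/DMPU, −78 °C; then 10, −78 °C to 0 °C
Reagents that add atoms: none
Why: The Horner–Wadsworth–Emmons olefination with the vinylogous phosphonate anion should form the (E)-C7=C8 bond and bring in the (E)-C9=C10 bond, the stabilised anion being too weak a base to deprotonate the free tertiary hydroxyls.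

**Step 8**
Reactants: 12 dienoate
Product: 13 (1R,2R)-1-[(1E,3E)-5-hydroxy-3-methylpenta-1,3-dien-1-yl]-2,6,6-trimethylcyclohexane-1,2-diol
Conditions: iBu2AlH (5 equiv), CH2Cl2, −78 °C to 0 °C; aq. potassium sodium tartrate
Reagents that add atoms: none
Why: Hydride reduction with iBu2AlH takes the dienoate to the primary allylic alcohol in 1,2-fashion, the excess reagent covering the two free hydroxyls.

**Step 9**
Reactants: 13 dienyl triol
Product: 14 [(2E,4E)-5-[(1R,2R)-1,2-dihydroxy-2,6,6-trimethylcyclohexyl]-3-methylpenta-2,4-dien-1-yl]triphenylphosphonium bromide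
Conditions: PPh3·HBr, MeOH/CH2Cl2, 0 °C to rt
Reagents that add atoms: triphenylphosphine hydrobromide, [Br-].[PH+](c1ccccc1)(c1ccccc1)c1ccccc1
Why: Triphenylphosphine hydrobromide should convert the primary allylic alcohol into the allylic phosphonium salt by substitution at C11, the standard way to C15 Wittig salts.

**Step 10**
Reactants: 15 (2E,4E,6E)-2,7-dimethylocta-2,4,6-trienedial; 16 diethyl (cyanomethyl)phosphonate
Product: 17 (2E,4E,6E,8E)-4,9-dimethyl-10-oxodeca-2,4,6,8-tetraenenitrile
Conditions: 16, NaH, THF, 0 °C; then added slowly to 15 (3 equiv), THF, 0 °C to rt; E isomer separated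
Reagents that add atoms: none
Why: A Horner–Wadsworth–Emmons olefination of one formyl group of the symmetrical dialdehyde, used in excess with inverse addition, should give mainly the mono-adduct with the new double bond E.

**Step 11**
Reactants: 14 phosphonium bromide; 17 aldehyde nitrile
Product: 19 (2E,4E,6E,8E,10E,12E,14E)-15-[(1R,2R)-1,2-dihydroxy-2,6,6-trimethylcyclohexyl]-4,9,13-trimethylpentadeca-2,4,6,8,10,12,14-heptaenenitrile, via dienyl ylide 18 (not isolated)
Conditions: NaOMe, MeOH/CH2Cl2, 0 °C to rt; then n-heptane, 80 °C (Z to E equilibration)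
Reagents that add atoms: none
Why: Wittig olefination of ylide 18 with the α-methyl enal of 17 forms the C11=C12 bond, and the Z isomer at this position should equilibrate thermally to the all-E polyene.

**Step 12**
Reactants: 19 heptaenenitrile
Product: 21 (2E,4E,6E,8E,10E,12E,14E)-15-[(1R,2R)-1,2-dihydroxy-2,6,6-trimethylcyclohexyl]-4,9,13-trimethylpentadeca-2,4,6,8,10,12,14-heptaenal (target), via aldimine 20 (not isolated)
Conditions: iBu2AlH (4 equiv), toluene, −78 °C; then aq. potassium sodium tartrate, 0 °C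
Reagents that add atoms: water, O
Why: iBu2AlH adds once to the conjugated nitrile (partial reduction of a nitrile) to give the N-aluminated aldimine, which is hydrolysed on work-up to the polyenal without touching the stereocentres or the E double bonds.

**Compound list**

1 | 3-methylbut-2-enal | CC(C)=CC=O | starting material
2 | [(2E)-4-ethoxy-2-methyl-4-oxobut-2-en-1-yl]triphenylphosphonium bromide | CCOC(=O)/C=C(\C)C[P+](c1ccccc1)(c1ccccc1)c1ccccc1.[Br-] | starting material
3 | ethyl (2E)-3-methyl-4-(triphenyl-λ5-phosphanylidene)but-2-enoate (allylic ylide) | CCOC(=O)/C=C(\C)C=P(c1ccccc1)(c1ccccc1)c1ccccc1 | intermediate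
4 | ethyl 3-methyl-2-(2-methyl-4-oxobutan-2-yl)-4-(triphenyl-λ5-phosphanylidene)but-2-enoate (delocalised ylide aldehyde) | CCOC(=O)C(=C(C)C=P(c1ccccc1)(c1ccccc1)c1ccccc1)C(C)(C)CC=O | intermediate
5 | ethyl 2,6,6-trimethylcyclohexa-1,3-diene-1-carboxylate (ethyl safranate) | CCOC(=O)C1=C(C)C=CCC1(C)C | intermediate
6 | ethyl 2,6,6-trimethylcyclohex-1-ene-1-carboxylate (ethyl β-cyclogeranate) | CCOC(=O)C1=C(C)CCCC1(C)C | intermediate
7 | (2,6,6-trimethylcyclohex-1-en-1-yl)methanol (β-cyclogeraniol) | OCC1=C(C)CCCC1(C)C | intermediate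
8 | [(1S,6S)-2,2,6-trimethyl-7-oxabicyclo[4.1.0]heptan-1-yl]methanol | OC[C@@]1(O2)C(C)(C)CCC[C@@]12C | intermediate
9 | (1S,2R)-1-(hydroxymethyl)-2,6,6-trimethylcyclohexane-1,2-diol | OC[C@@]1(O)C(C)(C)CCC[C@@]1(C)O | intermediate
10 | (1R,2R)-1,2-dihydroxy-2,6,6-trimethylcyclohexane-1-carbaldehyde | O=C[C@@]1(O)C(C)(C)CCC[C@@]1(C)O | intermediate
11 | ethyl (2E)-4-(diethoxyphosphoryl)-3-methylbut-2-enoate | CCOC(=O)/C=C(\C)CP(=O)(OCC)OCC | starting material
12 | ethyl (2E,4E)-5-[(1R,2R)-1,2-dihydroxy-2,6,6-trimethylcyclohexyl]-3-methylpenta-2,4-dienoate | CCOC(=O)/C=C(C)/C=C/[C@@]1(O)C(C)(C)CCC[C@@]1(C)O | intermediate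
13 | (1R,2R)-1-[(1E,3E)-5-hydroxy-3-methylpenta-1,3-dien-1-yl]-2,6,6-trimethylcyclohexane-1,2-diol | OC/C=C(C)/C=C/[C@@]1(O)C(C)(C)CCC[C@@]1(C)O | intermediate
14 | [(2E,4E)-5-[(1R,2R)-1,2-dihydroxy-2,6,6-trimethylcyclohexyl]-3-methylpenta-2,4-dien-1-yl]triphenylphosphonium bromide | [Br-].c1ccccc1[P+](c1ccccc1)(c1ccccc1)C/C=C(C)/C=C/[C@@]1(O)C(C)(C)CCC[C@@]1(C)O | intermediate
15 | (2E,4E,6E)-2,7-dimethylocta-2,4,6-trienedial | O=C/C(C)=C/C=C/C=C(C)/C=O | starting material
16 | diethyl (cyanomethyl)phosphonate | N#CCP(=O)(OCC)OCC | starting material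
17 | (2E,4E,6E,8E)-4,9-dimethyl-10-oxodeca-2,4,6,8-tetraenenitrile | N#C/C=C/C(C)=C/C=C/C=C(C)/C=O | intermediate
18 | (1R,2R)-2,6,6-trimethyl-1-[(1E,3E)-3-methyl-5-(triphenyl-λ5-phosphanylidene)penta-1,3-dien-1-yl]cyclohexane-1,2-diol (dienyl ylide) | c1ccccc1P(c1ccccc1)(c1ccccc1)=C/C=C(C)/C=C/[C@@]1(O)C(C)(C)CCC[C@@]1(C)O | intermediate
19 | (2E,4E,6E,8E,10E,12E,14E)-15-[(1R,2R)-1,2-dihydroxy-2,6,6-trimethylcyclohexyl]-4,9,13-trimethylpentadeca-2,4,6,8,10,12,14-heptaenenitrile | CC(/C=C/C#N)=C\C=C\C=C(C)\C=C\C=C(C)\C=C\[C@@]1(O)C(C)(C)CCC[C@@]1(C)O | intermediate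
20 | (1R,2R)-1-[(1E,3E,5E,7E,9E,11E,13E)-15-imino-3,7,12-trimethylpentadeca-1,3,5,7,9,11,13-heptaen-1-yl]-2,6,6-trimethylcyclohexane-1,2-diol (aldimine, formed N-aluminated) | CC(/C=C/C=N)=C\C=C\C=C(C)\C=C\C=C(C)\C=C\[C@@]1(O)C(C)(C)CCC[C@@]1(C)O | intermediate
21 | (2E,4E,6E,8E,10E,12E,14E)-15-[(1R,2R)-1,2-dihydroxy-2,6,6-trimethylcyclohexyl]-4,9,13-trimethylpentadeca-2,4,6,8,10,12,14-heptaenal | CC(/C=C/C=O)=C\C=C\C=C(C)\C=C\C=C(C)\C=C\[C@@]1(O)C(C)(C)CCC[C@@]1(C)O | target

**Step count.** Total: 12 steps. Longest linear sequence: 11 steps (steps 1–9, 11 and 12); step 10 prepares the partner 17.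

**Steps most likely to fail**

Step 1. Direct Wittig olefination at the ylide carbon may outrun conjugate addition to the hindered β,β-dimethyl terminus, so that the acyclic trienoate forms instead of the ring. The fallback sets out from compound 1 and uses a doubly stabilised nucleophile that can olefinate only after the conjugate addition. Compound 1 would be treated with the sodium salt (NaH, THF, rt to 60 °C) of ethyl 3-oxo-4-(triphenyl-λ5-phosphanylidene)butanoate F1; reversible conjugate addition of its β-keto ester anion and intramolecular Wittig closure should give ethyl 6,6-dimethyl-2-oxocyclohex-3-ene-1-carboxylate F2. Enol triflation (NaH, PhNTf2, THF, 0 °C) would give ethyl 6,6-dimethyl-2-{[(trifluoromethyl)sulfonyl]oxy}cyclohexa-1,3-diene-1-carboxylate F3, and iron-catalysed methylation (MeMgBr, Fe(acac)3 cat., THF/NMP, −20 °C) comes back to the route at compound 5.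

Step 9. Acid may ionise the tertiary allylic C6 hydroxyl (allylic transposition, dehydration or cyclic ether formation) in competition with phosphonium formation at C11. The fallback sets out from compound 13 and replaces the Wittig salt by a sulfone made without acid. A Mitsunobu reaction (1-phenyl-1H-tetrazole-5-thiol, PPh3, diisopropyl azodicarboxylate, THF, 0 °C) would give (1R,2R)-2,6,6-trimethyl-1-{(1E,3E)-3-methyl-5-[(1-phenyl-1H-tetrazol-5-yl)sulfanyl]penta-1,3-dien-1-yl}cyclohexane-1,2-diol F5. Oxidation ((NH4)6Mo7O24, H2O2, EtOH, 0 °C) would give (1R,2R)-2,6,6-trimethyl-1-{(1E,3E)-3-methyl-5-[(1-phenyl-1H-tetrazol-5-yl)sulfonyl]penta-1,3-dien-1-yl}cyclohexane-1,2-diol F6. Julia–Kocienski olefination of F6 with aldehyde 17 (KN(SiMe3)2, THF, −78 °C, then thermal equilibration) comes back to the route at compound 19.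

Step 5. Ionisation at C5 may be followed by semipinacol migration or elimination instead of anti capture by water, or the opening may lose its regio- and stereoselectivity. The fallback sets out from compound 8 and uses a chelation-directed opening by a carboxylate. Ti(OiPr)4 and benzoic acid (CH2Cl2, rt) should open the epoxide at C5 with inversion to give (1R,2S)-2-hydroxy-2-(hydroxymethyl)-1,3,3-trimethylcyclohexyl benzoate F4; methanolysis (K2CO3, MeOH, rt) comes back to the route at compound 9.

**Further compounds**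

F1 | step 1 | ethyl 3-oxo-4-(triphenyl-λ5-phosphanylidene)butanoate | CCOC(=O)CC(=O)C=P(c1ccccc1)(c1ccccc1)c1ccccc1
F2 | step 1 | ethyl 6,6-dimethyl-2-oxocyclohex-3-ene-1-carboxylate | CCOC(=O)C1C(=O)C=CCC1(C)C
F3 | step 1 | ethyl 6,6-dimethyl-2-{[(trifluoromethyl)sulfonyl]oxy}cyclohexa-1,3-diene-1-carboxylate | CCOC(=O)C1=C(OS(=O)(=O)C(F)(F)F)C=CCC1(C)C
F4 | step 5 | (1R,2S)-2-hydroxy-2-(hydroxymethyl)-1,3,3-trimethylcyclohexyl benzoate | OC[C@@]1(O)C(C)(C)CCC[C@@]1(C)OC(=O)c1ccccc1
F5 | step 9 | (1R,2R)-2,6,6-trimethyl-1-{(1E,3E)-3-methyl-5-[(1-phenyl-1H-tetrazol-5-yl)sulfanyl]penta-1,3-dien-1-yl}cyclohexane-1,2-diol | c1ccccc1-n1nnnc1SC/C=C(C)/C=C/[C@@]1(O)C(C)(C)CCC[C@@]1(C)O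
F6 | step 9 | (1R,2R)-2,6,6-trimethyl-1-{(1E,3E)-3-methyl-5-[(1-phenyl-1H-tetrazol-5-yl)sulfonyl]penta-1,3-dien-1-yl}cyclohexane-1,2-diol | c1ccccc1-n1nnnc1S(=O)(=O)C/C=C(C)/C=C/[C@@]1(O)C(C)(C)CCC[C@@]1(C)O
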